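**Retrosynthetic overview**
1. Feature: in the ten-membered ring, C7 (lactone O, next to C5=C6) is bonded to C8, and C8 carries the three-carbon unit C17/C18/C19. This is the retron of a [2,3]-Wittig shift of a C7–O–C19 ether.
2. Endgame: C8–OH/C17–H come from SmI2 opening of an 8,17-epoxy lactone, made by C7–OH-directed epoxidation of the C8=C17 enediol, which derives from the butenolide and, before it, the isopropenyl group. C5(Me)=C6(Cl) comes from syn methylmagnesiation/chlorination of the C5≡C6 alkynol.
3. Key disconnection: the ten-membered cycloalkynol (C7–OH, C8-isopropenyl) comes from a 13-membered propargylic (Z)-allylic ether fused to ring A.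
4. The 13-membered ring is closed by alkyne metathesis (C5≡C6). C8–C9 is made by Nozaki–Hiyama–Kishi coupling and C2–C3 by Grignard addition. Ring A comes from a catalytic asymmetric Diels–Alder reaction of (E)-piperylene with ethyl (E)-2-methyl-4-oxobut-2-enoate.
5. Ring order: ring A (six-membered), then the 13-membered ether, then the ten-membered carbocycle (contraction), then the γ-lactone.

Key step: step 21

Remark 1: briarane numbering is kept for all intermediates; β is the face of ring A that carries the C15 methyl group and α is the opposite face.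
Remark 2: the C8=C17 alkene of the macrocyclic ether is built Z (C9 cis to C19), because A(1,3) strain holds H9 in the alkene plane so the carbanion can reach only the C8 face anti to the C9–O bond, and on that face the Z-alkene (syn pair) leads to 7R whereas an E-alkene (anti pair) would lead to 7S.
Remark 3: the sense of induction in step 2 is assigned from the usual model (boron-bound s-trans enal, formyl C–H···O contact, one face stacked on a phenyl group); the antipodal catalyst is equally available.

**Step 1**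
Reactants: 1 ethyl 2-(triphenylphosphoranylidene)propanoate; 2 glyoxal
Product: 3 ethyl (E)-2-methyl-4-oxobut-2-enoate
Conditions: 2 (40 % aq., 5 equiv), CH2Cl2–H2O, 0 °C → rt
Reagents that add atoms: none
Why: Wittig olefination with a stabilised ylide gives the E-enoate (CHO trans to CO2Et), and the excess of glyoxal keeps the second formyl group from reacting.

**Step 2**
Reactants: 3 ethyl (E)-2-methyl-4-oxobut-2-enoate; 4 (E)-penta-1,3-diene
Product: 5 ethyl (1S,5S,6S)-6-formyl-1,5-dimethylcyclohex-3-ene-1-carboxylate (ring A: C15 methyl, C9 formyl and C20 methyl β; C2 ester α; C12=C13)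
Conditions: (R)-3,3-diphenyl-1-(2-methylphenyl)tetrahydro-1H,3H-pyrrolo[1,2-c][1,3,2]oxazaborole (20 mol %), HN(SO2CF3)2 (18 mol %), 4 (5 equiv), CH2Cl2, −78 → −40 °C
Reagents that add atoms: none
Why: Catalytic enantioselective Diels–Alder reaction in which the boron-bound formyl group controls regiochemistry (the free diene terminus C14 bonds to the β-carbon C1 and the methyl-bearing terminus C11 to C10, the ortho rule), CHO-endo addition places C9, C15 and C20 on one face, the E-dienophile keeps C2 trans to C9, and the catalyst phenyl group covers the Re face of C10 so that addition to the Si face sets C1, C10 and C11 in the absolute configuration of the target.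

**Step 3**
Reactants: 5 Diels–Alder aldehyde
Product: 6 C9 dimethyl acetal of 5
Conditions: HC(OMe)3, PPTS (cat.), MeOH, rt
Reagents that add atoms: trimethyl orthoformate COC(OC)OC
Why: Acid-catalysed acetalisation masks the formyl group and removes the acidity of H10, so C10 cannot epimerise in the basic steps that follow.

**Step 4**
Reactants: 6 acetal ester
Product: 7 12α,13α-epoxide of 6
Conditions: m-CPBA, NaHCO3, CH2Cl2, 0 °C
Reagents that add atoms: m-chloroperbenzoic acid OOC(=O)c1cccc(Cl)c1
Why: Prilezhaev epoxidation of the only alkene, where the β face is screened in both half-chairs (by the pseudoaxial C15 and C20 methyls in one, by the axial CH(OMe)2 group in the other), so oxygen should arrive on the α face and set the C12–O configuration.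

**Step 5**
Reactants: 7 α-epoxide
Product: 8 12α-hydroxy-13-ene ester
Conditions: LDA (3 equiv), THF, 0 → 40 °C; H2O
Reagents that add atoms: none
Why: Base-promoted isomerisation of an epoxide to an allylic alcohol by syn β-elimination, in which the amide held on the epoxide oxygen takes the syn proton of the less substituted neighbour (H14α of the CH2 group, not the tertiary H11), C13–O breaks, C13=C14 forms and the α C12–O bond is kept.

**Step 6**
Reactants: 8 allylic alcohol
Product: 9 12α-OTBS ester
Conditions: TBSCl, imidazole, DMF, 40 °C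
Reagents that add atoms: tert-butyldimethylsilyl chloride CC(C)(C)[Si](C)(C)Cl
Why: Standard silylation of the allylic alcohol under conditions (no silyl triflate) that leave the dimethyl acetal alone.

**Step 7**
Reactants: 9 silyl ether ester
Product: 10 C2 primary alcohol
Conditions: i-Bu2AlH (2.5 equiv), CH2Cl2, −78 → 0 °C; aq. potassium sodium tartrate
Reagents that add atoms: none
Why: Hydride reduction of the non-enolisable neopentyl ester to the primary alcohol, with acetal, silyl ether and alkene inert to i-Bu2AlH at this temperature.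

**Step 8**
Reactants: 10 primary alcohol
Product: 11 C2 aldehyde
Conditions: Dess–Martin periodinane, NaHCO3, CH2Cl2, rt
Reagents that add atoms: none
Why: Dess–Martin oxidation under buffered neutral conditions, giving an aldehyde that has no α-hydrogen and cannot epimerise.

**Step 9**
Reactants: 12 pent-3-yn-1-ol
Product: 13 5-bromopent-2-yne
Conditions: CBr4, PPh3, CH2Cl2, 0 °C
Reagents that add atoms: carbon tetrabromide BrC(Br)(Br)Br
Why: Appel reaction, an SN2 displacement of the oxyphosphonium group by bromide at a primary carbon that leaves the internal alkyne untouched.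

**Step 10**
Reactants: 11 C2 aldehyde; 13 5-bromopent-2-yne
Product: 15 C2 carbinol bearing the pent-3-ynyl chain (C2 epimers), via pent-3-ynylmagnesium bromide 14 (not isolated)
Conditions: 13, Mg, THF, rt; then 11, THF, −78 → 0 °C; H2O
Reagents that add atoms: none
Why: Grignard addition to the hindered but non-enolisable aldehyde forms C2–C3, and the facial bias of the quaternary C1 is not relied on because C2 is reset in steps 11 and 12.

**Step 11**
Reactants: 15 C2 carbinol
Product: 16 C2 ketone
Conditions: Dess–Martin periodinane, NaHCO3, CH2Cl2, rt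
Reagents that add atoms: none
Why: Dess–Martin oxidation removes the uncontrolled C2 centre.

**Step 12**
Reactants: 16 C2 ketone
Product: 17 (2S)-carbinol
Conditions: (R)-1-methyl-3,3-diphenyltetrahydro-1H,3H-pyrrolo[1,2-c][1,3,2]oxazaborole (0.5 equiv), BH3·SMe2, toluene, −30 °C; MeOH, then H2O
Reagents that add atoms: none
Why: CBS reduction in which the ketone binds with the quaternary C1 as the large and the C3 methylene as the small group, so the (R)-catalyst gives the 2S alcohol under reagent control, faster than borane can hydroborate the internal alkyne at this temperature.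

**Step 13**
Reactants: 17 (2S)-carbinol
Product: 20 (2S)-2,12-bis-OTBS C9 aldehyde, via bis-silyl ether acetal 18 (not isolated), via lutidinium salt 19 (not isolated)
Conditions: TBSOTf (1.5 equiv), 2,6-lutidine (6 equiv), CH2Cl2, 0 °C; then TESOTf (2 equiv), 0 °C; then H2O
Reagents that add atoms: tert-butyldimethylsilyl triflate CC(C)(C)[Si](C)(C)OS(=O)(=O)C(F)(F)F; water O
Why: Silyl triflate silylation of the hindered C2 alcohol followed in the same flask by silyl triflate/2,6-lutidine cleavage of the aldehyde acetal through its lutidinium salt, which water hydrolyses under weakly basic conditions that spare the TBS ethers and do not enolise the C9 aldehyde (C10 kept).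

**Step 14**
Reactants: 21 prop-2-yn-1-ol
Product: 23 (Z)-3-iodo-2-methylprop-2-en-1-ol, via oxamagnesacycle 22 (not isolated)
Conditions: MeMgBr (2.5 equiv), CuI (10 mol %), THF, −10 °C → rt; then I2, 0 °C; H2O
Reagents that add atoms: methylmagnesium bromide C[Mg]Br; iodine [I][I]
Why: Copper-catalysed anti-carbomagnesiation of propargyl alcohol puts methyl on C17 and magnesium on C8 cis to the CH2O arm in a five-membered chelate, and iodinolysis with retention gives the Z-iodide.

**Step 15**
Reactants: 23 (Z)-3-iodo-2-methylprop-2-en-1-ol; 24 1-bromobut-2-yne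
Product: 25 (Z)-3-(but-2-ynyloxy)-1-iodo-2-methylprop-1-ene
Conditions: NaH, THF, 0 °C; then 24, n-Bu4NI (cat.), rt
Reagents that add atoms: none
Why: Williamson ether synthesis (SN2 of the alkoxide on a primary propargylic bromide) forms the C19–O–C7 ether, and the vinyl iodide is inert to NaH.

**Step 16**
Reactants: 20 C9 aldehyde; 25 (Z)-iodo ether
Product: 27 C9 allylic alcohol (C9 epimers), via alkenylchromium dichloride 26 (not isolated)
Conditions: CrCl2 (4 equiv), NiCl2 (1 mol %), DMSO, rt; H2O
Reagents that add atoms: none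
Why: Nozaki–Hiyama–Kishi coupling forms C8–C9 with retention of the trisubstituted alkene geometry under non-basic conditions that tolerate the propargylic ether and do not epimerise C10, and the C9 centre is not relied on because it is reset in steps 17 and 18.

**Step 17**
Reactants: 27 allylic alcohol
Product: 28 (Z)-enone (C9 ketone)
Conditions: Dess–Martin periodinane, NaHCO3, CH2Cl2, 0 °C
Reagents that add atoms: none
Why: Dess–Martin oxidation under buffered conditions gives the enone without Z to E isomerisation or epimerisation at C10.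

**Step 18**
Reactants: 28 (Z)-enone
Product: 29 C9 allylic alcohol in the target configuration (9R by CIP in this compound)
Conditions: NaBH4, CeCl3·7H2O, MeOH, −78 °C
Reagents that add atoms: none
Why: Luche reduction (1,2-selective) in which the quaternary C1, the largest group on C10, stands anti to the incoming hydride and the carbonyl oxygen sits next to C11, so hydride adds to the face that gives the C9 configuration of the target, the opposite of what carbon nucleophiles give with aldehyde 20.

**Step 19**
Reactants: 29 allylic alcohol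
Product: 30 2,9,12-tris-OTBS diyne
Conditions: TBSOTf, 2,6-lutidine, CH2Cl2, 0 °C
Reagents that add atoms: tert-butyldimethylsilyl triflate CC(C)(C)[Si](C)(C)OS(=O)(=O)C(F)(F)F
Why: Silyl triflate silylation of the hindered allylic alcohol.

**Step 20**
Reactants: 30 tris-OTBS diyne
Product: 31 13-membered propargylic (Z)-allylic ether fused to ring A
Conditions: Mo(≡CC6H4-4-OMe)(OSiPh3)3 (5 mol %), MS 5 Å, toluene (2 mM), 60 °C
Reagents that add atoms: none
Why: Ring-closing alkyne metathesis joins C5 and C6 and closes the 13-membered ring, uptake of but-2-yne by the molecular sieves drives the equilibrium, and the molybdenum alkylidyne ignores alkenes, silyl ethers and the propargylic ether oxygen.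

**Step 21**
Reactants: 31 13-membered propargylic (Z)-allylic ether
Product: 34 ten-membered C5≡C6 cycloalkynol (7R-OH; 8S-isopropenyl), via C7-lithiated ether 32 (not isolated), via lithium alkoxide 33 (not isolated)
Conditions: n-BuLi (1.5 equiv), THF–hexane, −78 → −30 °C; H2O
Reagents that add atoms: none
Why: n-BuLi removes a C7 proton, the most acidic C–H because it is both propargylic and α to oxygen (C19–H is only allylic, C4–H has no oxygen), and the lithiated carbon attacks C8 through a five-membered envelope (C7, O, C19, C17, C8) while O–C19 breaks and C17=C19 forms in a concerted suprafacial [2,3]-sigmatropic shift. The closest known reaction type is the [2,3]-Wittig ring contraction of 13-membered propargylic allylic ethers to ten-membered cycloalkynols. The ten-membered ring is closed transannularly, by forming C7–C8 across the existing ring and extruding O, C19 and C17 from it, so no dilution-dependent cyclisation is involved. C8 is controlled by A(1,3) strain between C19H2 and C9, which keeps H9 in the alkene plane, places C10 and with it the whole tether including C7 on one face, and sets the C9–OTBS bond antiperiplanar to the incoming carbanion, so only that face of C8 is within reach. C7 is controlled by the alkynyl arm taking the exo position on the envelope, away from the C17 methyl group, which for a Z-alkene gives the syn (ring-cis) C7/C8 pair and, on the face just defined, 7R. The step needs C7 rather than C19 deprotonation (secured by propargylic acidity), [2,3] rather than [1,2] shift (secured by low temperature) and this face/exo combination; C8 is erased in step 25, so C7 is the lasting centre.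

**Step 22**
Reactants: 34 cycloalkynol
Product: 35 allylic diol (the isopropenyl CH3 becomes CH2OH; this carbon is called C19 from here on and the methylene carbon C18)
Conditions: SeO2 (0.5 equiv), t-BuOOH (2 equiv), CH2Cl2, 0 °C
Reagents that add atoms: tert-butyl hydroperoxide CC(C)(C)OO
Why: Riley allylic oxidation (ene reaction, then [2,3]-shift) of the isopropenyl group, the only unhindered 1,1-disubstituted alkene, run before the chloroalkene exists so that no second allylic methyl competes, with the methyl group reacting rather than the buried tertiary H8.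

**Step 23**
Reactants: 35 allylic diol
Product: 37 (5E)-6-chloro-5-methyl diol, via C6-alkenylmagnesium bromide 36 (not isolated)
Conditions: Fe(acac)3 (20 mol %), MeMgBr (6 equiv), THF, 0 °C → rt; then NCS, THF, −78 → −20 °C; H2O
Reagents that add atoms: methylmagnesium bromide C[Mg]Br; N-chlorosuccinimide O=C1CCC(=O)N1Cl
Why: Alkoxide-directed iron-catalysed syn-carbomagnesiation of a propargylic alcohol followed by electrophilic chlorination, in which the C7 magnesium alkoxide steers methyl to the distal C5 and magnesium to C6, and syn addition across the ring alkyne can only give the ring-cis alkene with CH3 and MgBr (then Cl, with retention) on the same side, which is the alkene geometry of the target.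

**Step 24**
Reactants: 37 chloro diol
Product: 39 cis-fused α-methylene-γ-lactone, via lactol 38 (not isolated)
Conditions: TEMPO (20 mol %), PhI(OAc)2 (2.5 equiv), CH2Cl2, rt
Reagents that add atoms: none
Why: Oxoammonium-mediated oxidative lactonisation of a 1,4-diol, in which the primary allylic alcohol is oxidised first, the C7 hydroxyl closes the lactol, and the lactol is oxidised on, faster than the hindered secondary C7 alcohol itself.

**Step 25**
Reactants: 39 α-methylene lactone
Product: 40 C8=C17 butenolide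
Conditions: RhCl3·3H2O (10 mol %), EtOH–toluene, 75 °C
Reagents that add atoms: none
Why: Rhodium hydride alkene isomerisation (addition–elimination), in which Rh–H adds to the exocyclic methylene from the convex face that also carries H8 and β-hydride elimination of H8 gives the more substituted conjugated butenolide without base, so the now acidic H7 is not touched and only C8 is erased.

**Step 26**
Reactants: 40 butenolide
Product: 41 (E)-C8=C17 ene-1,4-diol (C7–OH, C19–OH)
Conditions: i-Bu2AlH (4 equiv), CH2Cl2, −78 → −20 °C; aq. potassium sodium tartrate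
Reagents that add atoms: none
Why: Exhaustive 1,2-reduction of the butenolide gives the enediol with C7 cis to C19 as fixed by the former ring, and the non-acidic work-up avoids dehydration of the lactol stage to a furan.

**Step 27**
Reactants: 41 enediol
Product: 42 8,17-epoxy diol (epoxide oxygen on the face syn to O7)
Conditions: m-CPBA, NaHCO3, CH2Cl2, −20 °C
Reagents that add atoms: m-chloroperbenzoic acid OOC(=O)c1cccc(Cl)c1
Why: Hydroxyl-directed peracid epoxidation of the electron-rich tetrasubstituted alkene (the chloroalkene and the hindered ring A alkene are much slower), in which A(1,3) strain with C19H2 holds H7 in the alkene plane so that the hydrogen-bonded peracid is delivered from the O7 side (threo mode) while the C9–OTBS group blocks the other face, which sets C8–O as in the target.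

**Step 28**
Reactants: 42 epoxy diol
Product: 44 8,17-epoxy-γ-lactone, via epoxy lactol 43 (not isolated)
Conditions: TEMPO (20 mol %), PhI(OAc)2 (2.5 equiv), NaHCO3, CH2Cl2, rt
Reagents that add atoms: none
Why: Oxoammonium-mediated oxidative lactonisation of the 1,4-diol as in step 24, buffered so that the tetrasubstituted epoxide survives.

**Step 29**
Reactants: 44 epoxy lactone
Product: 46 8-hydroxy lactone (C17 epimers), via samarium enolate 45 (not isolated)
Conditions: SmI2 (2.5 equiv), HMPA, Me2NCH2CH2OH, THF, −78 °C; H2O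
Reagents that add atoms: none
Why: SmI2 reduction of an α,β-epoxy ester, in which two single-electron transfers break the C17–O bond α to the carbonyl and leave the C8–O bond set in step 27 untouched, the enolate being protonated without reliance on the C17 outcome.

**Step 30**
Reactants: 46 8-hydroxy lactone (C17 epimers)
Product: 47 (17R)-8-hydroxy lactone
Conditions: DBU (0.3 equiv), toluene, rt
Reagents that add atoms: none
Why: Base-mediated epimerisation under thermodynamic control at C17, now the only acidic centre, lets the C18 methyl settle trans to the bulky C9 branch on C8 (cis to the small hydroxyl), which is 17R.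

**Step 31**
Reactants: 47 tris-OTBS hydroxy lactone
Product: 48 2,8,9,12-tetraol
Conditions: HF·pyridine, THF–pyridine, 0 → 40 °C
Reagents that add atoms: none
Why: Fluoride-mediated desilylation under mildly acidic conditions, which avoids base-induced migration of the lactone from O7 to O9.

**Step 32**
Reactants: 48 tetraol
Product: 51 CNP0296164.1 (target), via phenylboronate 49 (not isolated), via phenylboronate diacetate 50 (not isolated)
Conditions: PhB(OH)2 (1.05 equiv), MS 4 Å, CH2Cl2, rt; then Ac2O, pyridine, DMAP (cat.), rt; then pinacol, rt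
Reagents that add atoms: acetic anhydride CC(=O)OC(C)=O
Why: Transient cyclic boronate protection of the only 1,2-diol (C8/C9), then DMAP-catalysed acetylation of the two free secondary alcohols (C2, C12), then transesterification of the boronate to pinacol, which leaves 8-OH and 9-OH free and keeps O9 from attacking the lactone.

**Compound list**
1 | ethyl 2-(triphenylphosphoranylidene)propanoate | CCOC(=O)C(C)=P(c1ccccc1)(c1ccccc1)c1ccccc1 | starting material
2 | glyoxal | O=CC=O | starting material
3 | ethyl (E)-2-methyl-4-oxobut-2-enoate | CCOC(=O)/C(C)=C/C=O | intermediate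
4 | (E)-penta-1,3-diene | C=C/C=C/C | starting material
5 | ethyl (1S,5S,6S)-6-formyl-1,5-dimethylcyclohex-3-ene-1-carboxylate | O=C[C@H]1[C@@H](C)C=CC[C@@]1(C(=O)OCC)C | intermediate
6 | C9 dimethyl acetal of 5 | COC(OC)[C@H]1[C@@H](C)C=CC[C@@]1(C(=O)OCC)C | intermediate
7 | 12α,13α-epoxide | COC(OC)[C@H]1[C@@H](C)[C@@H]2O[C@@H]2C[C@@]1(C(=O)OCC)C | intermediate
8 | 12α-hydroxy-13-ene ester | COC(OC)[C@H]1[C@@H](C)[C@H](O)C=C[C@@]1(C(=O)OCC)C | intermediate
9 | 12α-OTBS ester | COC(OC)[C@H]1[C@@H](C)[C@H](O[Si](C)(C)C(C)(C)C)C=C[C@@]1(C(=O)OCC)C | intermediate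
10 | C2 primary alcohol | COC(OC)[C@H]1[C@@H](C)[C@H](O[Si](C)(C)C(C)(C)C)C=C[C@@]1(CO)C | intermediate
11 | C2 aldehyde | COC(OC)[C@H]1[C@@H](C)[C@H](O[Si](C)(C)C(C)(C)C)C=C[C@@]1(C=O)C | intermediate
12 | pent-3-yn-1-ol | CC#CCCO | starting material
13 | 5-bromopent-2-yne | CC#CCCBr | intermediate
14 | pent-3-ynylmagnesium bromide | CC#CCC[Mg]Br | intermediate
15 | C2 carbinol (C2 epimers) | COC(OC)[C@H]1[C@@H](C)[C@H](O[Si](C)(C)C(C)(C)C)C=C[C@@]1(C(O)CCC#CC)C | intermediate
16 | C2 ketone | COC(OC)[C@H]1[C@@H](C)[C@H](O[Si](C)(C)C(C)(C)C)C=C[C@@]1(C(=O)CCC#CC)C | intermediate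
17 | (2S)-carbinol | COC(OC)[C@H]1[C@@H](C)[C@H](O[Si](C)(C)C(C)(C)C)C=C[C@@]1([C@@H](O)CCC#CC)C | intermediate
18 | (2S)-2,12-bis-OTBS acetal | COC(OC)[C@H]1[C@@H](C)[C@H](O[Si](C)(C)C(C)(C)C)C=C[C@@]1([C@@H](O[Si](C)(C)C(C)(C)C)CCC#CC)C | intermediate
19 | C9 methoxy(2,6-lutidinium) triflate | COC([n+]2c(C)cccc2C)[C@H]1[C@@H](C)[C@H](O[Si](C)(C)C(C)(C)C)C=C[C@@]1([C@@H](O[Si](C)(C)C(C)(C)C)CCC#CC)C.[O-]S(=O)(=O)C(F)(F)F | intermediate
20 | (2S)-2,12-bis-OTBS C9 aldehyde | O=C[C@H]1[C@@H](C)[C@H](O[Si](C)(C)C(C)(C)C)C=C[C@@]1([C@@H](O[Si](C)(C)C(C)(C)C)CCC#CC)C | intermediate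
21 | prop-2-yn-1-ol | C#CCO | starting material
22 | 4-methyl-2,5-dihydro-1,2-oxamagnesole | CC1=C[Mg]OC1 | intermediate
23 | (Z)-3-iodo-2-methylprop-2-en-1-ol | OC/C(C)=C\I | intermediate
24 | 1-bromobut-2-yne | CC#CCBr | starting material
25 | (Z)-3-(but-2-ynyloxy)-1-iodo-2-methylprop-1-ene | CC#CCOC/C(C)=C\I | intermediate
26 | (Z)-alkenylchromium dichloride | CC#CCOC/C(C)=C\[Cr](Cl)Cl | intermediate
27 | C9 allylic alcohol (C9 epimers) | CC#CCOC/C(C)=C\C(O)[C@H]1[C@@H](C)[C@H](O[Si](C)(C)C(C)(C)C)C=C[C@@]1([C@@H](O[Si](C)(C)C(C)(C)C)CCC#CC)C | intermediate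
28 | (Z)-enone | CC#CCOC/C(C)=C\C(=O)[C@H]1[C@@H](C)[C@H](O[Si](C)(C)C(C)(C)C)C=C[C@@]1([C@@H](O[Si](C)(C)C(C)(C)C)CCC#CC)C | intermediate
29 | C9 allylic alcohol, target configuration | CC#CCOC/C(C)=C\[C@@H](O)[C@H]1[C@@H](C)[C@H](O[Si](C)(C)C(C)(C)C)C=C[C@@]1([C@@H](O[Si](C)(C)C(C)(C)C)CCC#CC)C | intermediate
30 | 2,9,12-tris-OTBS diyne | CC#CCOC/C(C)=C\[C@@H](O[Si](C)(C)C(C)(C)C)[C@H]1[C@@H](C)[C@H](O[Si](C)(C)C(C)(C)C)C=C[C@@]1([C@@H](O[Si](C)(C)C(C)(C)C)CCC#CC)C | intermediate
31 | 13-membered propargylic (Z)-allylic ether | CC(C)(C)[Si](C)(C)O[C@H]1CCC#CCOC/C(C)=C\[C@@H](O[Si](C)(C)C(C)(C)C)[C@H]2[C@@H](C)[C@H](O[Si](C)(C)C(C)(C)C)C=C[C@@]21C | intermediate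
32 | C7-lithiated ether | CC(C)(C)[Si](C)(C)O[C@H]1CCC#CC([Li])OC/C(C)=C\[C@@H](O[Si](C)(C)C(C)(C)C)[C@H]2[C@@H](C)[C@H](O[Si](C)(C)C(C)(C)C)C=C[C@@]21C | intermediate
33 | lithium alkoxide of 34 | CC(C)(C)[Si](C)(C)O[C@H]1CCC#C[C@H](O[Li])[C@H](C(C)=C)[C@@H](O[Si](C)(C)C(C)(C)C)[C@H]2[C@@H](C)[C@H](O[Si](C)(C)C(C)(C)C)C=C[C@@]21C | intermediate
34 | ten-membered cycloalkynol (7R, 8S) | CC(C)(C)[Si](C)(C)O[C@H]1CCC#C[C@H](O)[C@H](C(C)=C)[C@@H](O[Si](C)(C)C(C)(C)C)[C@H]2[C@@H](C)[C@H](O[Si](C)(C)C(C)(C)C)C=C[C@@]21C | intermediate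
35 | allylic diol | CC(C)(C)[Si](C)(C)O[C@H]1CCC#C[C@H](O)[C@H](C(=C)CO)[C@@H](O[Si](C)(C)C(C)(C)C)[C@H]2[C@@H](C)[C@H](O[Si](C)(C)C(C)(C)C)C=C[C@@]21C | intermediate
36 | C6-alkenylmagnesium bromide bis(alkoxide) | CC(C)(C)[Si](C)(C)O[C@H]1CC/C(C)=C(/[Mg]Br)[C@H](O[Mg]Br)[C@H](C(=C)CO[Mg]Br)[C@@H](O[Si](C)(C)C(C)(C)C)[C@H]2[C@@H](C)[C@H](O[Si](C)(C)C(C)(C)C)C=C[C@@]21C | intermediate
37 | 6-chloro-5-methyl diol | CC(C)(C)[Si](C)(C)O[C@H]1CC/C(C)=C(/Cl)[C@H](O)[C@H](C(=C)CO)[C@@H](O[Si](C)(C)C(C)(C)C)[C@H]2[C@@H](C)[C@H](O[Si](C)(C)C(C)(C)C)C=C[C@@]21C | intermediate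
38 | α-methylene lactol | CC(C)(C)[Si](C)(C)O[C@H]1CC/C(C)=C(/Cl)[C@@H]3OC(O)C(=C)[C@@H]3[C@@H](O[Si](C)(C)C(C)(C)C)[C@H]2[C@@H](C)[C@H](O[Si](C)(C)C(C)(C)C)C=C[C@@]21C | intermediate
39 | cis-fused α-methylene-γ-lactone | CC(C)(C)[Si](C)(C)O[C@H]1CC/C(C)=C(/Cl)[C@@H]3OC(=O)C(=C)[C@@H]3[C@@H](O[Si](C)(C)C(C)(C)C)[C@H]2[C@@H](C)[C@H](O[Si](C)(C)C(C)(C)C)C=C[C@@]21C | intermediate
40 | C8=C17 butenolide | CC(C)(C)[Si](C)(C)O[C@H]1CC/C(C)=C(/Cl)[C@@H]3OC(=O)C(C)=C3[C@@H](O[Si](C)(C)C(C)(C)C)[C@H]2[C@@H](C)[C@H](O[Si](C)(C)C(C)(C)C)C=C[C@@]21C | intermediate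
41 | (E)-C8=C17 ene-1,4-diol | CC(C)(C)[Si](C)(C)O[C@H]1CC/C(C)=C(/Cl)[C@H](O)/C(=C(/C)CO)[C@@H](O[Si](C)(C)C(C)(C)C)[C@H]2[C@@H](C)[C@H](O[Si](C)(C)C(C)(C)C)C=C[C@@]21C | intermediate
42 | 8,17-epoxy diol | CC(C)(C)[Si](C)(C)O[C@H]1CC/C(C)=C(/Cl)[C@H](O)[C@]4(O[C@@]4(C)CO)[C@@H](O[Si](C)(C)C(C)(C)C)[C@H]2[C@@H](C)[C@H](O[Si](C)(C)C(C)(C)C)C=C[C@@]21C | intermediate
43 | 8,17-epoxy lactol | CC(C)(C)[Si](C)(C)O[C@H]1CC/C(C)=C(/Cl)[C@@H]3OC(O)[C@]4(C)O[C@]34[C@@H](O[Si](C)(C)C(C)(C)C)[C@H]2[C@@H](C)[C@H](O[Si](C)(C)C(C)(C)C)C=C[C@@]21C | intermediate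
44 | 8,17-epoxy-γ-lactone | CC(C)(C)[Si](C)(C)O[C@H]1CC/C(C)=C(/Cl)[C@@H]3OC(=O)[C@]4(C)O[C@]34[C@@H](O[Si](C)(C)C(C)(C)C)[C@H]2[C@@H](C)[C@H](O[Si](C)(C)C(C)(C)C)C=C[C@@]21C | intermediate
45 | samarium enolate alkoxide | CC(C)(C)[Si](C)(C)O[C@H]1CC/C(C)=C(/Cl)[C@@H]3OC(O[Sm](I)I)=C(C)[C@@]3(O[Sm](I)I)[C@@H](O[Si](C)(C)C(C)(C)C)[C@H]2[C@@H](C)[C@H](O[Si](C)(C)C(C)(C)C)C=C[C@@]21C | intermediate
46 | 8-hydroxy lactone (C17 epimers) | CC(C)(C)[Si](C)(C)O[C@H]1CC/C(C)=C(/Cl)[C@@H]3OC(=O)C(C)[C@@]3(O)[C@@H](O[Si](C)(C)C(C)(C)C)[C@H]2[C@@H](C)[C@H](O[Si](C)(C)C(C)(C)C)C=C[C@@]21C | intermediate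
47 | (17R)-8-hydroxy lactone | CC(C)(C)[Si](C)(C)O[C@H]1CC/C(C)=C(/Cl)[C@@H]3OC(=O)[C@H](C)[C@@]3(O)[C@@H](O[Si](C)(C)C(C)(C)C)[C@H]2[C@@H](C)[C@H](O[Si](C)(C)C(C)(C)C)C=C[C@@]21C | intermediate
48 | 2,8,9,12-tetraol | O[C@H]1CC/C(C)=C(/Cl)[C@@H]3OC(=O)[C@H](C)[C@@]3(O)[C@@H](O)[C@H]2[C@@H](C)[C@H](O)C=C[C@@]21C | intermediate
49 | 8,9-phenylboronate diol | O[C@H]1CC/C(C)=C(/Cl)[C@@H]3OC(=O)[C@H](C)[C@]34OB(c5ccccc5)O[C@H]4[C@H]2[C@@H](C)[C@H](O)C=C[C@@]21C | intermediate
50 | 8,9-phenylboronate 2,12-diacetate | CC(=O)O[C@H]1CC/C(C)=C(/Cl)[C@@H]3OC(=O)[C@H](C)[C@]34OB(c5ccccc5)O[C@H]4[C@H]2[C@@H](C)[C@H](OC(C)=O)C=C[C@@]21C | intermediate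
51 | CNP0296164.1 | CC(=O)O[C@H]1CC/C(C)=C(/Cl)[C@@H]2OC(=O)[C@H](C)[C@@]2(O)[C@@H](O)[C@H]2[C@@H](C)[C@H](OC(C)=O)C=C[C@@]21C | target

**Step count**
Total steps: 32. Longest linear sequence: 29 (steps 1–8, 10–13, 16–32).

**Three steps most likely to fail**

Step 21. The strained bicyclic envelope may lose its facial or exo/endo preference, so that the wrong C7 configuration is formed, or the radical [1,2]-shift may compete. The fallback sets out from 31 and returns at 34. The rearrangement is used only to make the ring, and C7 is then set by reagent control. The alkynol obtained from 31, in the worst case the 7-epi-cycloalkynol F1, is oxidised with Dess–Martin periodinane to the ten-membered ynone F2. Noyori-type asymmetric transfer hydrogenation with RuCl(p-cymene)[(R,R)-TsDPEN] in i-PrOH, in which the alkynyl group acts as the unsaturated substituent, should then give the 7R alcohol 34.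

Step 23. Carbometalation of the hindered ring alkyne may be slow or regiochemically unselective, or the chlorinating agent may oxidise the magnesium alkoxides. The fallback sets out from 34 and returns at 37, and it fixes the regiochemistry by polarity instead of a directing group. Alcohol 34 is oxidised with Dess–Martin periodinane to the conjugated ynone F3. Me2CuLi adds methyl to the β-carbon C5, and the copper allenolate is chlorinated at C6 with NCS to give the α-chloro-β-methyl cyclodecenone F4 (ring-cis alkene, the less strained geometry). CBS reduction with catecholborane (chloroalkenyl as the large group), using the catalyst enantiomer that sets C7 as in the target, gives the 7R chloro allylic alcohol F5. SeO2/t-BuOOH oxidation of its isopropenyl methyl group then gives 37.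

Step 2. Bond formation at the fully substituted β-carbon C1 may be sluggish, and the ester may compete for the Lewis acid and erode regio- or enantioselectivity. The fallback sets out from 1 and returns at 5, and it replaces the catalyst by a covalently bound auxiliary on C9.
- Ylide 1 and glyoxylic acid give the half-ester (E)-4-ethoxy-3-methyl-4-oxobut-2-enoic acid F6.
- Its mixed pivalic anhydride (PivCl, Et3N, LiCl) acylates (S)-4-benzyloxazolidin-2-one to give the N-enoyl imide F7.
- The Et2AlCl chelate of F7 (s-cis enoyl, benzyl group covering the Re face of C10) adds 4 in the ortho/endo mode to give the imide cycloadduct F8.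
- LiBH4 removes the auxiliary without touching the hindered ester to give the C9 primary alcohol F9.
- Dess–Martin oxidation of F9 gives 5.

**Further compounds**
F1 | step 21 | 7-epi-cycloalkynol | CC(C)(C)[Si](C)(C)O[C@H]1CCC#C[C@@H](O)[C@H](C(C)=C)[C@@H](O[Si](C)(C)C(C)(C)C)[C@H]2[C@@H](C)[C@H](O[Si](C)(C)C(C)(C)C)C=C[C@@]21C
F2 | step 21 | ten-membered ynone | CC(C)(C)[Si](C)(C)O[C@H]1CCC#CC(=O)[C@H](C(C)=C)[C@@H](O[Si](C)(C)C(C)(C)C)[C@H]2[C@@H](C)[C@H](O[Si](C)(C)C(C)(C)C)C=C[C@@]21C
F3 | step 23 | conjugated ynone | CC(C)(C)[Si](C)(C)O[C@H]1CCC#CC(=O)[C@H](C(C)=C)[C@@H](O[Si](C)(C)C(C)(C)C)[C@H]2[C@@H](C)[C@H](O[Si](C)(C)C(C)(C)C)C=C[C@@]21C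
F4 | step 23 | α-chloro-β-methyl cyclodecenone | CC(C)(C)[Si](C)(C)O[C@H]1CC/C(C)=C(/Cl)C(=O)[C@H](C(C)=C)[C@@H](O[Si](C)(C)C(C)(C)C)[C@H]2[C@@H](C)[C@H](O[Si](C)(C)C(C)(C)C)C=C[C@@]21C
F5 | step 23 | 7R chloro allylic alcohol | CC(C)(C)[Si](C)(C)O[C@H]1CC/C(C)=C(/Cl)[C@H](O)[C@H](C(C)=C)[C@@H](O[Si](C)(C)C(C)(C)C)[C@H]2[C@@H](C)[C@H](O[Si](C)(C)C(C)(C)C)C=C[C@@]21C
F6 | step 2 | (E)-4-ethoxy-3-methyl-4-oxobut-2-enoic acid | CCOC(=O)/C(C)=C/C(=O)O
F7 | step 2 | N-enoyl imide | CCOC(=O)/C(C)=C/C(=O)N1[C@@H](Cc2ccccc2)COC1=O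
F8 | step 2 | imide cycloadduct | O=C(N2[C@@H](Cc3ccccc3)COC2=O)[C@H]1[C@@H](C)C=CC[C@@]1(C(=O)OCC)C
F9 | step 2 | C9 primary alcohol | OC[C@H]1[C@@H](C)C=CC[C@@]1(C(=O)OCC)C
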